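**Retrosynthetic overview**
1. Target ⇐ C7 ketone by methylenation; ring B is closed last by intramolecular C6–C1 enolate alkylation, which sets the spiro centre C6 from C10.
2. Ring A is closed before it: C6–C11 bond by bromine-assisted ionization of a tertiary chloride onto a C6=C7 silyl enol ether, with C10–Br carried through unchanged.
3. Key C6–C7 bond: two aldehyde carbons are joined, the C7 aldehyde acting as an acyl anion equivalent (α-siloxy phosphonium ylide) that olefinates the C6 aldehyde and delivers that enol ether directly.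
4. Fragment 1 (C1–C6) comes from geraniol and fragment 2 (C7–C11) from prenol plus an acetaldehyde imine; C2/C3 and C10 come from catalytic enantioselective bromochlorination of the two allylic alcohols; ring order A then B.

Assumption: atom labels follow chamigrane numbering (ring B = C1–C5, C6 spiro, ring A = C7–C11); the SMILES is read as (2S,3R,6R,10R) with Br and Cl cis on ring B; in steps 1 and 4 the ligand antipode that gives the stated product is used; N-cyclohexylethanimine is taken as purchasable.

**Step 1**
Reactants: 1 geraniol [(2E)-3,7-dimethylocta-2,6-dien-1-ol]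
Product: 2 (2S,3R)-2-bromo-3-chloro-3,7-dimethyloct-6-en-1-ol
Conditions: NBS (1.1 equiv), ClTi(OiPr)3 (1.1 equiv), chiral Schiff-base diol ligand L (20 mol %), hexanes, −20 °C
Reagents that add atoms: N-bromosuccinimide O=C1CCC(=O)N1Br; chlorotitanium triisopropoxide CC(C)O[Ti](Cl)(OC(C)C)OC(C)C
Why: Titanium-alkoxide-directed catalytic enantioselective bromochlorination of an allylic alcohol (Burns type): the alkoxide-bound alkene takes bromine on the ligand-selected face and chloride anti at the tertiary carbon (Markovnikov), so anti addition to the E-alkene sets C2 (S) and C3 (R) together in the relationship that becomes cis once C1 and C4 are tied into ring B, while the remote 6,7-alkene, which lacks the directing alkoxide, is left alone.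

**Step 2**
Reactants: 2 (2S,3R)-2-bromo-3-chloro-3,7-dimethyloct-6-en-1-ol
Product: 3 (2S,3R)-2-bromo-3-chloro-3,7-dimethyloct-6-en-1-yl 4-methylbenzenesulfonate
Conditions: TsCl, Et3N, DMAP (cat.), CH2Cl2, 0 °C
Reagents that add atoms: 4-methylbenzenesulfonyl chloride Cc1ccc(cc1)S(=O)(=O)Cl
Why: Routine O-sulfonylation of the primary alcohol, which blocks base-induced epoxide formation from the bromohydrin and installs the leaving group needed in step 9 without touching a stereocentre.

**Step 3**
Reactants: 3 (2S,3R)-2-bromo-3-chloro-3,7-dimethyloct-6-en-1-yl 4-methylbenzenesulfonate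
Product: 5 (2S,3R)-2-bromo-3-chloro-3-methyl-6-oxohexyl 4-methylbenzenesulfonate, via ozonide 4 (not isolated)
Conditions: O3, CH2Cl2, −78 °C; then Me2S, −78 → 23 °C
Reagents that add atoms: ozone [O-][O+]=O
Why: Ozonolysis with reductive work-up cleaves the only C=C to the C6 aldehyde; alkyl halides and the sulfonate are inert to ozone at −78 °C and no stereocentre is involved.

**Step 4**
Reactants: 6 prenol (3-methylbut-2-en-1-ol)
Product: 7 (R)-2-bromo-3-chloro-3-methylbutan-1-ol
Conditions: NBS (1.1 equiv), ClTi(OiPr)3 (1.1 equiv), ent-L (20 mol %), hexanes, −20 °C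
Reagents that add atoms: N-bromosuccinimide O=C1CCC(=O)N1Br; chlorotitanium triisopropoxide CC(C)O[Ti](Cl)(OC(C)C)OC(C)C
Why: The same titanium-mediated enantioselective bromochlorination of an allylic alcohol, run with the antipodal ligand, puts Br on C10 and Cl (Markovnikov) on C11 and sets C10 as R, the only stereocentre of fragment 2.

**Step 5**
Reactants: 7 (R)-2-bromo-3-chloro-3-methylbutan-1-ol
Product: 8 (R)-2-bromo-3-chloro-3-methylbutyl trifluoromethanesulfonate
Conditions: Tf2O, 2,6-lutidine, CH2Cl2, −78 °C (used crude)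
Reagents that add atoms: trifluoromethanesulfonic anhydride FC(F)(F)S(=O)(=O)OS(=O)(=O)C(F)(F)F
Why: Low-temperature triflation of a primary alcohol with a hindered pyridine base gives the reactive C9 electrophile without disturbing C10.

**Step 6**
Reactants: 8 (R)-2-bromo-3-chloro-3-methylbutyl trifluoromethanesulfonate; 9 N-cyclohexylethanimine
Product: 12 (R)-4-bromo-5-chloro-5-methylhexanal, via lithium aza-enolate 10 (not isolated), via alkylated imine 11 (not isolated)
Conditions: 9, LiN(iPr)2, THF, −78 → 0 °C; then 8, −78 °C; then aq. oxalic acid, 0 → 23 °C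
Reagents that add atoms: water O
Why: Stork–Wittig metalloenamine alkylation: the lithium aza-enolate of the acetaldehyde imine (an acetaldehyde enolate equivalent that cannot self-condense) displaces the primary triflate by SN2 at −78 °C faster than it eliminates or attacks the hindered secondary bromide, and mild acid hydrolysis frees the aldehyde with C10 untouched.

**Step 7 (key step)**
Reactants: 12 (R)-4-bromo-5-chloro-5-methylhexanal; 5 (2S,3R)-2-bromo-3-chloro-3-methyl-6-oxohexyl 4-methylbenzenesulfonate
Product: 15 (2S,3R,10R)-2,10-dibromo-7-(tert-butyldimethylsilyloxy)-3,11-dichloro-3,11-dimethyldodec-6-en-1-yl 4-methylbenzenesulfonate (E/Z mixture), via phosphonium triflate 13 (not isolated), via ylide 14 (not isolated)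
Conditions: 12, PPh3, TBSOTf, CH2Cl2, −78 → 0 °C; then LiN(SiMe3)2, THF, −78 °C; then 5, −78 → 23 °C
Reagents that add atoms: tert-butyldimethylsilyl trifluoromethanesulfonate CC(C)(C)[Si](C)(C)OS(=O)(=O)C(F)(F)F
Why: Proposed new method: PPh3 and TBSOTf convert aldehyde 12 into its O,P-acetal phosphonium salt, whose deprotonation makes the former carbonyl carbon C7 a nucleophilic ylide carbon (an acyl anion equivalent), and Wittig olefination of the second aldehyde carbon C6 of 5 then joins two normally electrophilic carbons and gives the C6=C7 silyl enol ether regiospecifically, which enolization of the corresponding ketone could not do; the closest known reaction types are phosphoniosilylation of carbonyl compounds followed by ylide formation and Wittig reaction (Kozikowski) and Wittig reactions of α-alkoxy ylides such as Ph3P=CHOMe; no stereocentre is formed and the E/Z ratio is irrelevant because C6 is re-enolized in step 9.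

**Step 8**
Reactants: 15 (2S,3R,10R)-2,10-dibromo-7-(tert-butyldimethylsilyloxy)-3,11-dichloro-3,11-dimethyldodec-6-en-1-yl 4-methylbenzenesulfonate
Product: 16 (2S,3R)-2-bromo-5-[(3R)-3-bromo-2,2-dimethyl-6-oxocyclohexyl]-3-chloro-3-methylpentyl 4-methylbenzenesulfonate (both epimers at ring carbon C6)
Conditions: ZnCl2 (0.2 equiv), CH2Cl2, −40 → 0 °C
Reagents that add atoms: none
Why: Proposed new method: ZnCl2 ionizes the tertiary C11–Cl bond with participation of the antiperiplanar C10 bromine to a bromonium ion that keeps the C10 configuration, the tethered enol ether carbon C6 opens it at C11 through a six-membered chair (Br equatorial), and chloride removes silicon as TBSCl so that ZnCl2 turns over; the closest known reaction types are the Lewis-acid α-tert-alkylation of silyl enol ethers with tertiary chlorides (Reetz) and the enantiospecific bromonium polyene cyclization launched by solvolysis of a vicinal bromochloride; the other tertiary chloride (C3) has no nucleophile within reach of a six-membered ring and its ion pair can only return chloride to C3, and the new C6–H centre is a mixture that step 9 erases.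

**Step 9**
Reactants: 16 (2S,3R)-2-bromo-5-[(3R)-3-bromo-2,2-dimethyl-6-oxocyclohexyl]-3-chloro-3-methylpentyl 4-methylbenzenesulfonate
Product: 18 (2S,3R,6S,10R)-2,10-dibromo-3-chloro-3,11,11-trimethylspiro[5.5]undecan-7-one, via potassium enolate 17 (not isolated)
Conditions: KN(SiMe3)2 (0.95 equiv), THF, −78 → 0 °C
Reagents that add atoms: none
Why: Intramolecular enolate C-alkylation (6-exo-tet spiroannulation): with slightly less than one equivalent of base the enolates equilibrate through free ketone and only the C6 enolate can reach the primary sulfonate through a six-membered transition state, the new C6–C1 bond forming axially on ring A, anti to the axial C11 methyl and trans to the equatorial C10 bromine, which fixes the spiro centre from C10 (6S here, the same spatial arrangement as 6R in the target).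

**Step 10**
Reactants: 18 (2S,3R,6S,10R)-2,10-dibromo-3-chloro-3,11,11-trimethylspiro[5.5]undecan-7-one
Product: 19 (2S,3R,6R,10R)-2,10-dibromo-3-chloro-3,11,11-trimethyl-7-methylidenespiro[5.5]undecane (CNP0211773.4)
Conditions: Cp2TiMe2 (3 equiv), toluene, 65 °C, dark
Reagents that add atoms: dimethyltitanocene Cp2TiMe2 C[Ti](C)(C1C=CC=C1)C1C=CC=C1
Why: Petasis methylenation (titanocene methylidene formed thermally from Cp2TiMe2) converts the hindered, enolizable C7 ketone into the exocyclic alkene under non-basic conditions, so the γ-bromide is not lost to cyclopropane formation and no stereocentre is touched (C6 becomes R only because the CIP priorities change).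

**Compound list**
1 | geraniol | CC(C)=CCC/C(C)=C/CO | starting material
2 | (2S,3R)-2-bromo-3-chloro-3,7-dimethyloct-6-en-1-ol | OC[C@H](Br)[C@](C)(Cl)CCC=C(C)C | intermediate
3 | (2S,3R)-2-bromo-3-chloro-3,7-dimethyloct-6-en-1-yl 4-methylbenzenesulfonate | Cc1ccc(cc1)S(=O)(=O)OC[C@H](Br)[C@](C)(Cl)CCC=C(C)C | intermediate
4 | ozonide (1,2,4-trioxolane) of 3 | Cc1ccc(cc1)S(=O)(=O)OC[C@H](Br)[C@](C)(Cl)CCC1OOC(C)(C)O1 | intermediate (not isolated)
5 | (2S,3R)-2-bromo-3-chloro-3-methyl-6-oxohexyl 4-methylbenzenesulfonate | Cc1ccc(cc1)S(=O)(=O)OC[C@H](Br)[C@](C)(Cl)CCC=O | intermediate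
6 | prenol | CC(C)=CCO | starting material
7 | (R)-2-bromo-3-chloro-3-methylbutan-1-ol | OC[C@@H](Br)C(C)(C)Cl | intermediate
8 | (R)-2-bromo-3-chloro-3-methylbutyl trifluoromethanesulfonate | FC(F)(F)S(=O)(=O)OC[C@@H](Br)C(C)(C)Cl | intermediate
9 | N-cyclohexylethanimine | CC=NC1CCCCC1 | starting material
10 | lithium aza-enolate of 9 (lithium N-cyclohexylethenamide) | [Li]N(C=C)C1CCCCC1 | intermediate (not isolated)
11 | (R)-4-bromo-5-chloro-N-cyclohexyl-5-methylhexan-1-imine | C(CC[C@@H](Br)C(C)(C)Cl)=NC1CCCCC1 | intermediate (not isolated)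
12 | (R)-4-bromo-5-chloro-5-methylhexanal | O=CCC[C@@H](Br)C(C)(C)Cl | intermediate
13 | [(4R)-4-bromo-1-(tert-butyldimethylsilyloxy)-5-chloro-5-methylhexyl]triphenylphosphonium trifluoromethanesulfonate | CC(C)(C)[Si](C)(C)OC(CC[C@@H](Br)C(C)(C)Cl)[P+](c1ccccc1)(c1ccccc1)c1ccccc1.[O-]S(=O)(=O)C(F)(F)F | intermediate (not isolated)
14 | [(4R)-4-bromo-1-(tert-butyldimethylsilyloxy)-5-chloro-5-methylhexylidene]triphenylphosphorane | CC(C)(C)[Si](C)(C)OC(CC[C@@H](Br)C(C)(C)Cl)=P(c1ccccc1)(c1ccccc1)c1ccccc1 | intermediate (not isolated)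
15 | (2S,3R,10R)-2,10-dibromo-7-(tert-butyldimethylsilyloxy)-3,11-dichloro-3,11-dimethyldodec-6-en-1-yl 4-methylbenzenesulfonate (E/Z mixture) | Cc1ccc(cc1)S(=O)(=O)OC[C@H](Br)[C@](C)(Cl)CCC=C(O[Si](C)(C)C(C)(C)C)CC[C@@H](Br)C(C)(C)Cl | intermediate
16 | (2S,3R)-2-bromo-5-[(3R)-3-bromo-2,2-dimethyl-6-oxocyclohexyl]-3-chloro-3-methylpentyl 4-methylbenzenesulfonate (C6 epimers) | Cc1ccc(cc1)S(=O)(=O)OC[C@H](Br)[C@](C)(Cl)CCC1C(=O)CC[C@@H](Br)C1(C)C | intermediate
17 | potassium C6=C7 enolate of 16 | [K+].Cc1ccc(cc1)S(=O)(=O)OC[C@H](Br)[C@](C)(Cl)CCC1=C([O-])CC[C@@H](Br)C1(C)C | intermediate (not isolated)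
18 | (2S,3R,6S,10R)-2,10-dibromo-3-chloro-3,11,11-trimethylspiro[5.5]undecan-7-one | O=C1CC[C@@H](Br)C(C)(C)[C@@]12CC[C@@](C)(Cl)[C@@H](Br)C2 | intermediate
19 | (2S,3R,6R,10R)-2,10-dibromo-3-chloro-3,11,11-trimethyl-7-methylidenespiro[5.5]undecane | C=C1CC[C@@H](Br)C(C)(C)[C@@]12CC[C@@](C)(Cl)[C@@H](Br)C2 | target

**Step count and risks**
Total steps: 10 (steps 1–3 and 4–6 run in parallel). Longest linear sequence: 7 steps (1→2→3→7→8→9→10, or 4→5→6→7→8→9→10).
Stereocentres: C2 and C3 are set in step 1, C10 in step 4, C6 in step 9.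

Most likely to fail:

Step 7. The α-siloxy ylide may move silicon (to carbon, or to the betaine oxygen, giving an acylsilane or an acyloin ether) instead of olefinating. The fallback sets out from 12 and uses the established α-methoxy ylide. Acetalization (HC(OMe)3, MeOH, cat. TsOH) gives (R)-4-bromo-5-chloro-1,1-dimethoxy-5-methylhexane F1. Ph3P·HBF4 converts it into [(4R)-4-bromo-5-chloro-1-methoxy-5-methylhexyl]triphenylphosphonium tetrafluoroborate F2. LiN(SiMe3)2 gives [(4R)-4-bromo-5-chloro-1-methoxy-5-methylhexylidene]triphenylphosphorane F3, and Wittig reaction with 5 gives (2S,3R,10R)-2,10-dibromo-3,11-dichloro-7-methoxy-3,11-dimethyldodec-6-en-1-yl 4-methylbenzenesulfonate F4. Under the conditions of step 8 (chloride takes off the O-methyl group) F4 comes back to the route at 16.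

Step 8. The acyclic C3 chloride may ionize competitively, or silicon may be lost before the C–C bond forms.

Step 9. The C6–C1 bond is congested, and the wrong enolate or E2 loss of sulfonate or bromide may compete. The fallback sets out from 16 and generates the C6 enolate regiospecifically and metal-free. TMSOTf/Et3N under equilibrating conditions gives the more substituted silyl enol ether (2S,3R)-2-bromo-5-[(5R)-5-bromo-6,6-dimethyl-2-(trimethylsilyloxy)cyclohex-1-en-1-yl]-3-chloro-3-methylpentyl 4-methylbenzenesulfonate F5, separated from its regioisomer. Anhydrous Bu4N+ Ph3SiF2− releases the tetrabutylammonium C6=C7 enolate of 16 F6, which alkylates intramolecularly and comes back to the route at 18.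

**Further compounds**
F1 | step 7 | (R)-4-bromo-5-chloro-1,1-dimethoxy-5-methylhexane | COC(OC)CC[C@@H](Br)C(C)(C)Cl
F2 | step 7 | [(4R)-4-bromo-5-chloro-1-methoxy-5-methylhexyl]triphenylphosphonium tetrafluoroborate | COC(CC[C@@H](Br)C(C)(C)Cl)[P+](c1ccccc1)(c1ccccc1)c1ccccc1.F[B-](F)(F)F
F3 | step 7 | [(4R)-4-bromo-5-chloro-1-methoxy-5-methylhexylidene]triphenylphosphorane | COC(CC[C@@H](Br)C(C)(C)Cl)=P(c1ccccc1)(c1ccccc1)c1ccccc1
F4 | step 7 | (2S,3R,10R)-2,10-dibromo-3,11-dichloro-7-methoxy-3,11-dimethyldodec-6-en-1-yl 4-methylbenzenesulfonate | Cc1ccc(cc1)S(=O)(=O)OC[C@H](Br)[C@](C)(Cl)CCC=C(OC)CC[C@@H](Br)C(C)(C)Cl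
F5 | step 9 | (2S,3R)-2-bromo-5-[(5R)-5-bromo-6,6-dimethyl-2-(trimethylsilyloxy)cyclohex-1-en-1-yl]-3-chloro-3-methylpentyl 4-methylbenzenesulfonate | Cc1ccc(cc1)S(=O)(=O)OC[C@H](Br)[C@](C)(Cl)CCC1=C(O[Si](C)(C)C)CC[C@@H](Br)C1(C)C
F6 | step 9 | tetrabutylammonium C6=C7 enolate of 16 | CCCC[N+](CCCC)(CCCC)CCCC.Cc1ccc(cc1)S(=O)(=O)OC[C@H](Br)[C@](C)(Cl)CCC1=C([O-])CC[C@@H](Br)C1(C)C
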